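## The problem

Compound 28 is a sesquilignan built on a cis-fused 3,7-dioxabicyclo[3.3.0]octane. Ring A (C7, O, C9', C8', C8) carries a guaiacyl group at C7 on the convex face, ring B (C7', O, C9, C8, C8') carries a syringyl group at C7' on the concave face, and O-4 of that syringyl ring is bound to C8'' of a threo syringylglycerol chain (lignan numbering, kept for all intermediates). There are six stereocentres: 7R, 8S, 8'S and 7'S in the bicycle, 7''R and 8''R in the chain. The chain is separated from the bicycle by an aryl ether and a benzene ring, so neither part can control the other and each must be made as a single enantiomer. Inside the core, C8 and C8' are coupled (cis fusion is the only possibility once both rings exist) and can pass information to C7 and C7' only through a ring that contains them. The two benzylic centres ask for opposite things: exo at C7, the thermodynamic position, and endo at C7', the disfavoured one. The endo centre must therefore be set under kinetic control and never be allowed to ionise afterwards, because electron-rich benzylic ethers and alcohols of this kind epimerise in acid or close onto the neighbouring arene. The free phenols are sensitive to oxidants, periodate included, and have to stay masked until the last step. The feature that opens the plan is the C9–C8–C8'–C9' chain with an oxygen at each end: it is a butyrolactone in disguise, and in the corresponding butenolide C8 is an acceptor and C8' then a donor, the polarity needed to attach C7 as an acyl anion and C7' as an aldehyde. Since C9 ends as an oxygen-bound CH2 group, it can carry one extra carbon that fixes the absolute configuration and is cut off later.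

## Retrosynthesis

**28 from 27.** The last operation should only free the two phenols and the two side-chain hydroxyls. All four are therefore carried as silyl ethers in 27 and released together by fluoride. This avoids acid, which would epimerise the endo C7' ether, and hydrogenolysis, which threatens three benzylic C–O bonds.

**27 from 25.** Both tetrahydrofuran rings are cut at the primary carbon: O–C9' in ring A and O–C9 in ring B, leading to tetraol 25 through its bis-sulfonate 26. The neighbouring cut at the benzylic C–O bonds would run through benzylic cations and give the exo,exo isomer. Cutting on the primary side leaves the C7–O and C7'–O bonds intact, so the carbinol configurations of 25 are carried into 27 with retention. The forward reaction has to sulfonylate only the two primary hydroxyls and then close two rings by 5-exo-tet displacement.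

**25 from 23 and 22.** The primary carbinol C9 of 25 is traced to a secondary carbinol bearing one extra hydroxymethyl carbon (C10) in pentaol 23. Glycol cleavage and reduction of the resulting aldehyde 24 remove C10. Pentaol 23 is the hydride-reduction product of γ-lactone 22, whose ring is the C9'–C8'–C8–C9 chain. Keeping C10 until this point is what allows one stereocentre of a chiral-pool lactone to set C8 and C8' absolutely.

**22 from 21, 20 and 19.** The (7R)-carbinol of 22 is taken back to aryl ketone 21. The α-carbon C8 is flanked by two ring carbons whose substituents both point to the opposite face, so substrate bias should be small and an external chiral reducing agent is asked to decide. Ketone 21 comes from dithiane 20, and 20 from its dimethoxytrityl ether 19. The trityl-type group is removed first, while the only benzylic carbinol present is the deactivated aldol hydroxyl and no hydroxyl sits in position to trap a cation.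

**19 from 3, 5 and 16 (key disconnection).** The C7–C8 and C7'–C8' bonds are cut together. This is preferred to the C8–C8' cut (an oxidative dimerisation), which cannot tell the two aryl groups apart, fix the absolute configuration or give an endo aryl group. The three precursors are of very different complexity but each is simple in kind: dithiane 3, butenolide 5 and aldehyde 16, which already holds the complete side chain. The forward reaction must add lithiated 3 in 1,4-fashion anti to the bulky ether of 5, trap the enolate with 16 anti to the new substituent, and give the anti aldol at C7'. The dimethoxytrityl ether is chosen over the plain trityl ether because it gives the same shielding but leaves under acid weak enough to spare a primary TBS ether and a benzylic carbinol.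

**16 from 14, 13, 12, 10 and 7.** The aldehyde carbon of 16 is introduced last by formylation of aryllithium 15, made from bromide 14. A bromide is an inert placeholder for a formyl group that would not survive enolate chemistry. The tris-silyl ether 14 comes from diol 13, and 13 from imide 12 by reductive removal of the auxiliary. The C7''–C8'' bond of 12 is cut as a syn-selective auxiliary-controlled glycolate aldol between aryloxyacetyl imide 10 and aldehyde 7. A syn aldol of an α-aryloxy imide is the threo relationship, and the (S)-benzyl auxiliary gives (7''R,8''R). The alternative, dihydroxylation of a cinnamate followed by etherification at C8'' with inversion, would give the erythro series.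

**Small building blocks.** Dithiane 3 comes from vanillin 1 through phenol 2. Butenolide 5 is the ether of the chiral-pool butenolide 4. Aldehyde 7 is silylated syringaldehyde 6. Imide 10 is made by O-alkylation of 4-bromo-2,6-dimethoxyphenol 8 with chloroacetyl imide 9.

## Roads not taken

Alternative 1: Ring B is cut at O–C9 and traced to a dihydrofuran. In the forward key step a tertiary amine catalyst opens the lactone-fused aroyl cyclopropane A2 at its CH2 carbon (C9), and the enolate oxygen of the aryl ketone displaces the ammonium group. This nucleophile-catalysed Cloke–Wilson-type ring expansion gives the dihydrofuran-fused lactone A1, in which ring A already exists as a lactone with the exo guaiacyl group and C7'=C8' is an enol ether.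
- Merits: the key step is catalytic and mild. The endo syringyl group would arise from cis addition of hydrogen to the convex face of A1, a kinetic delivery that suits the disfavoured centre well. No carbon has to be excised afterwards.
- Weak points: the enol ether of A1 is tetrasubstituted and conjugated to the lactone carbonyl, so it is hard to hydrogenate, and the benzylic C7–O lactone bond on an electron-rich ring is prone to hydrogenolysis under the forcing conditions needed. The lactone carbonyl C9' must still be taken down to CH2 by reduction and re-closure. A2 must be made enantiopure by a cyclopropanation that carries the whole side-chain-bearing aroyl group.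
- Comparison: in how it sets C7' this road is at least equal to the chosen plan. The chosen plan sets against it polar bond formations with close precedent, one chiral-pool stereocentre for the whole core, and no hydrogenation in the presence of benzylic C–O bonds.

Alternative 2: Three bonds are cut at once: O–C9, C8–C8' and the lactone O–C7. In the forward cascade the alkoxide of the threo epoxy alcohol A4 adds to dimethyl methylenemalonate A5, the malonate anion opens the epoxide at C8' with inversion to close ring B, and the released C9' alkoxide lactonises onto one ester to give the cis-fused lactone ester A3 with the endo syringyl group.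
- Merits: both rings and three bonds form in one operation. C7' comes from a carbinol and C8' from an epoxide, both accessible by asymmetric epoxidation. In bond economy this is clearly better than the chosen plan.
- Weak points: A3 still lacks the guaiacyl group, and C7 is a lactone carbonyl. Attaching the aryl group requires addition to the lactone and reductive removal of the lactol hydroxyl with a Lewis acid and a silane, conditions under which the endo C7' ether epimerises and the benzylic silyl ether of the side chain ionises. The angular ester at C8 must then be removed. A5 polymerises readily, and A4 needs a kinetic resolution of a side-chain-bearing vinyl carbinol.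
- Comparison: the chosen plan is longer to the bicycle, but it brings in both aryl groups before any ring closure and closes both rings under basic SN2 conditions that never put the endo centre at risk.

Alternative 3: The C7'–C8' bond is cut. In the forward step a dirhodium tetracarboxylate catalyst turns the α-diazo lactone A7 into a carbenoid at C8' that inserts into a benzylic C–H bond of the tethered syringylmethyl ether, closing ring B and giving the furofuranone A6 with endo syringyl and exo guaiacyl groups.
- Merits: this kind of 1,5-insertion is known to favour the endo-aryl, cis-fused product, so the hardest stereocentre is fixed by the mechanism. The endgame (lactone reduction and one ring closure on the primary side) would be shorter than in the chosen plan.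
- Weak points: the carbenoid meets four electron-rich arenes and many ether oxygens. Cycloaddition to an arene and oxonium ylide formation compete with insertion, and the selectivity has to hold for a benzylic ether that carries the bulky side chain. A7 needs an enantioselective route to a trans lactone, an etherification with an unstable electron-rich benzyl halide, and a diazo transfer.
- Comparison: for directness at C7' this road is as good as or better than the chosen plan. The chosen plan sets against it a convergent three-fragment coupling in which the side-chain fragment enters as an ordinary aldehyde, and a stepwise fallback for each stereocentre.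

Key step: step 10

Remark: compounds 4, 8 and 9 are taken as purchased (4 is the chiral-pool butenolide classically prepared from L-glutamic acid). ArG = 3-methoxy-4-(triisopropylsilyloxy)phenyl. ArS = 3,5-dimethoxy-4-{[(1R,2R)-1,3-bis(tert-butyldimethylsilyloxy)-1-(4-tert-butyldimethylsilyloxy-3,5-dimethoxyphenyl)propan-2-yl]oxy}phenyl. DMTr = bis(4-methoxyphenyl)(phenyl)methyl. C10 is the extra carbon on C9.

## Route

Step 1
Reactants: 1 vanillin (4-hydroxy-3-methoxybenzaldehyde)
Product: 2 2-(4-hydroxy-3-methoxyphenyl)-1,3-dithiane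
Conditions: HS(CH2)3SH, BF3·OEt2 (cat.), CH2Cl2, 0 °C → rt
Reagents that add atoms: propane-1,3-dithiol, SCCCS
Why: Lewis-acid-catalysed dithioacetalisation of an aromatic aldehyde; the free phenol does not interfere, and the dithiane turns C7 into a latent acyl anion.

Step 2
Reactants: 2 2-(4-hydroxy-3-methoxyphenyl)-1,3-dithiane
Product: 3 2-[3-methoxy-4-(triisopropylsilyloxy)phenyl]-1,3-dithiane
Conditions: TIPSCl, imidazole, DMF, rt
Reagents that add atoms: triisopropylsilyl chloride, CC(C)[Si](Cl)(C(C)C)C(C)C
Why: Imidazole-promoted silylation of a phenol; the hindered aryl silyl ether should survive butyllithium and hydride reagents and leave with fluoride at the end.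

Step 3
Reactants: 4 (S)-5-(hydroxymethyl)furan-2(5H)-one
Product: 5 (S)-5-(DMTr-oxymethyl)furan-2(5H)-one
Conditions: DMTrCl, pyridine, CH2Cl2, 0 °C → rt
Reagents that add atoms: 4,4'-dimethoxytrityl chloride, COc1ccc(C(Cl)(c2ccccc2)c2ccc(OC)cc2)cc1
Why: Tritylation of a primary alcohol under weakly basic conditions that do not enolise the butenolide, so the stereocentre is untouched; the bulky ether is the facial shield of the key step.

Step 4
Reactants: 6 syringaldehyde (4-hydroxy-3,5-dimethoxybenzaldehyde)
Product: 7 4-(tert-butyldimethylsilyloxy)-3,5-dimethoxybenzaldehyde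
Conditions: TBSCl, imidazole, DMF, rt
Reagents that add atoms: tert-butyldimethylsilyl chloride, CC(C)(C)[Si](C)(C)Cl
Why: Standard phenol silylation; the ether is flanked by two methoxy groups and should be robust to the boron aldol, borohydride and organolithium steps that follow.

Step 5
Reactants: 8 4-bromo-2,6-dimethoxyphenol; 9 (S)-4-benzyl-3-(chloroacetyl)oxazolidin-2-one
Product: 10 (S)-4-benzyl-3-[(4-bromo-2,6-dimethoxyphenoxy)acetyl]oxazolidin-2-one
Conditions: K2CO3, NaI (cat.), acetone, rt → 40 °C
Reagents that add atoms: none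
Why: Williamson ether synthesis at an α-halo carbonyl carbon with iodide (Finkelstein) activation; carbonate is too weak a nucleophile to open the imide, and the bromine atom is the placeholder for the later formyl group.

Step 6
Reactants: 10 (S)-4-benzyl-3-[(4-bromo-2,6-dimethoxyphenoxy)acetyl]oxazolidin-2-one; 7 4-(tert-butyldimethylsilyloxy)-3,5-dimethoxybenzaldehyde
Product: 12 (S)-4-benzyl-3-[(2S,3R)-2-(4-bromo-2,6-dimethoxyphenoxy)-3-hydroxy-3-(4-tert-butyldimethylsilyloxy-3,5-dimethoxyphenyl)propanoyl]oxazolidin-2-one, via boron enolate 11 (not isolated)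
Conditions: Bu2BOTf, iPr2NEt, CH2Cl2, −78 → 0 °C; 7, −78 → 0 °C; H2O2, MeOH, pH 7 buffer, 0 °C
Reagents that add atoms: none
Why: Evans syn-aldol reaction of a glycolate-type imide: the Z boron enolate 11 reacts through a chair Zimmerman–Traxler transition state on the face away from the benzyl group. This should set (2S,3R), the threo relationship and both side-chain stereocentres (later C8'' and C7'').

Step 7
Reactants: 12 the syn aldol imide
Product: 13 (1R,2R)-2-(4-bromo-2,6-dimethoxyphenoxy)-1-(4-tert-butyldimethylsilyloxy-3,5-dimethoxyphenyl)propane-1,3-diol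
Conditions: LiBH4, THF–MeOH, 0 °C
Reagents that add atoms: none
Why: Reductive cleavage of the auxiliary at the exocyclic imide carbonyl gives the primary alcohol C9''; aryl bromide, aryl silyl ether and both stereocentres are not touched.

Step 8
Reactants: 13 the (1R,2R)-diol
Product: 14 5-bromo-2-{[(1R,2R)-1,3-bis(tert-butyldimethylsilyloxy)-1-(4-tert-butyldimethylsilyloxy-3,5-dimethoxyphenyl)propan-2-yl]oxy}-1,3-dimethoxybenzene (ArS–Br)
Conditions: TBSOTf, 2,6-lutidine, CH2Cl2, 0 °C
Reagents that add atoms: tert-butyldimethylsilyl trifluoromethanesulfonate, CC(C)(C)[Si](C)(C)OS(=O)(=O)C(F)(F)F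
Why: The silyl triflate silylates both the primary and the hindered benzylic hydroxyl in one operation; all side-chain oxygens are then masked as fluoride-labile ethers.

Step 9
Reactants: 14 ArS–Br
Product: 16 4-{[(1R,2R)-1,3-bis(tert-butyldimethylsilyloxy)-1-(4-tert-butyldimethylsilyloxy-3,5-dimethoxyphenyl)propan-2-yl]oxy}-3,5-dimethoxybenzaldehyde (ArS–CHO), via aryllithium 15 (not isolated)
Conditions: n-BuLi, THF, −78 °C; DMF, −78 → 0 °C; H2O
Reagents that add atoms: N,N-dimethylformamide, CN(C)C=O
Why: Bromine–lithium exchange is faster at −78 °C than any deprotonation of the silyl ethers or methoxyarenes, and the aryllithium is formylated by the formamide (Bouveault aldehyde synthesis), which installs C7'.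

Step 10
Reactants: 3 2-ArG-1,3-dithiane; 5 (S)-5-(DMTr-oxymethyl)furan-2(5H)-one; 16 ArS–CHO
Product: 19 (3R,4S,5S)-4-(2-ArG-1,3-dithian-2-yl)-5-(DMTr-oxymethyl)-3-[(S)-hydroxy(ArS)methyl]dihydrofuran-2(3H)-one, via lithiated dithiane 17 (not isolated), via lithium enolate 18 (not isolated)
Conditions: 3, n-BuLi, THF, −78 → −30 °C; 5, −78 °C; 16, −78 °C; AcOH, −78 °C
Reagents that add atoms: none
Why: Butyllithium deprotonates 3 to the acyl anion equivalent 17, which adds in a Michael sense to C8 of butenolide 5 (C7–C8) to give lactone enolate 18; this then adds to the formyl carbon of 16 (C7'–C8'), and cold acetic acid freezes the aldolate. The closest known reaction type is the tandem conjugate addition–aldol trapping of 2-aryl-2-lithio-1,3-dithianes with γ-(trityloxymethyl)butenolides and aromatic aldehydes. No ring is closed here; both rings are closed later on the primary carbons. C8 is controlled by the C9 stereocentre of 5, because the nucleophile enters anti to the CH2ODMTr group. C8' is controlled by C8, because the aldehyde meets the enolate face opposite to the bulky dithianyl group, which gives the trans,trans lactone. C7' is controlled by the enolate geometry, which the ring fixes as E: a closed chair transition state with the aryl group equatorial leads to the anti aldol, the (S)-carbinol that later becomes the endo syringyl centre. The step needs 1,4- rather than 1,2-addition, secured by the delocalised benzylic dithianyl anion and the unsaturated lactone. It also needs a kinetic aldol, secured by low temperature and the acidic quench, which suppress retro-aldol equilibration.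

Step 11
Reactants: 19 the key lactone
Product: 20 (3R,4S,5S)-4-(2-ArG-1,3-dithian-2-yl)-5-(hydroxymethyl)-3-[(S)-hydroxy(ArS)methyl]dihydrofuran-2(3H)-one
Conditions: Cl2CHCO2H (3% v/v), CH2Cl2–MeOH, 0 °C, minutes; pyridine quench
Reagents that add atoms: none
Why: The dimethoxytrityl ether ionises under acid far too weak to ionise the lactone-bound benzylic carbinol or to cleave TBS ethers, and methanol traps the cation; at this stage no hydroxyl is placed to capture a benzylic cation.

Step 12
Reactants: 20 the dithiane lactone diol
Product: 21 (3R,4S,5S)-4-[3-methoxy-4-(triisopropylsilyloxy)benzoyl]-5-(hydroxymethyl)-3-[(S)-hydroxy(ArS)methyl]dihydrofuran-2(3H)-one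
Conditions: MeI, CaCO3, MeCN–H2O (4:1), 40 °C
Reagents that add atoms: water, O
Why: Alkylative dithiane hydrolysis (S-methylation, aryl-assisted thionium ion formation, hydration); the CaCO3-buffered, near-neutral medium avoids both β-elimination of the lactone oxygen from the new ketone and retro-aldol cleavage.

Step 13
Reactants: 21 the keto lactone
Product: 22 (3R,4R,5S)-4-[(R)-hydroxy(ArG)methyl]-5-(hydroxymethyl)-3-[(S)-hydroxy(ArS)methyl]dihydrofuran-2(3H)-one
Conditions: 1-methyl-3,3-diphenyltetrahydro-1H,3H-pyrrolo[1,2-c][1,3,2]oxazaborole (Me-CBS, 0.5 equiv, antipode that gives the 7R configuration), BH3·SMe2, THF, −20 °C; MeOH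
Reagents that add atoms: none
Why: Corey–Bakshi–Shibata reduction of an aryl ketone: with the aryl group as the large substituent the catalyst of the appropriate hand should deliver hydride to the Si face and give the (7R)-carbinol. The substituents on both ring carbons flanking C8 point to the far face, so the substrate's own bias should be small. The lactone is inert to borane at this temperature, and the free hydroxyls only consume reagent.

Step 14
Reactants: 22 the hydroxy lactone
Product: 23 (1R,2R,3S,4S)-1-ArG-4-ArS-2-[(S)-1,2-dihydroxyethyl]-3-(hydroxymethyl)butane-1,4-diol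
Conditions: LiBH4, THF, 0 °C → rt; H2O
Reagents that add atoms: none
Why: Borohydride reduction of the γ-lactone to the diol leaves the silyl ethers alone and exposes the C9/C10 glycol, the only vicinal diol in the molecule; any lactone isomer formed by acyl migration in 22 would give the same pentaol.

Step 15
Reactants: 23 the pentaol
Product: 25 (1R,2S,3S,4S)-1-ArG-4-ArS-2,3-bis(hydroxymethyl)butane-1,4-diol, via hydroxy aldehyde 24 (not isolated)
Conditions: NaIO4, THF–pH 7 buffer, 0 °C; extractive work-up; NaBH4, MeOH, 0 °C
Reagents that add atoms: none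
Why: Malaprade glycol cleavage excises C10 and leaves C9 as an aldehyde, which is reduced at once to the primary alcohol. The aldehyde is held largely as a lactol, and the neutral buffer with immediate reduction should prevent epimerisation at C8; the phenols are still silylated and are not attacked by periodate.

Step 16
Reactants: 25 the tetraol
Product: 27 tetrasilyl ether of 28 [(7R,8S,7'S,8'S)-7-ArG-7'-ArS furofuran], via bis-mesylate 26 (not isolated)
Conditions: MsCl (2.2 equiv), pyridine, CH2Cl2, 0 °C → rt
Reagents that add atoms: none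
Why: The two primary hydroxyls are sulfonylated in preference to the hindered benzylic ones, and each benzylic hydroxyl then displaces the mesylate four atoms away (two intramolecular Williamson etherifications, 5-exo-tet). The benzylic C–O bonds are not broken, so C7 and C7' are retained as exo guaiacyl and endo syringyl, and the cis fusion is the only one possible.

Step 17
Reactants: 27 the tetrasilyl ether
Product: 28 the target, (7R,8S,7'S,8'S,7''R,8''R)
Conditions: Bu4NF, AcOH, THF, 0 °C → rt
Reagents that add atoms: none
Why: Fluoride cleaves the aryl TIPS, aryl TBS, primary TBS and benzylic TBS ethers in one operation; buffering with acetic acid keeps the medium away from both strong base (phenoxide side reactions) and acid (epimerisation of the endo benzylic ether).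

## Compound list

1 | vanillin | COc1cc(C=O)ccc1O | starting material
2 | 2-(4-hydroxy-3-methoxyphenyl)-1,3-dithiane | COc1cc(C2SCCCS2)ccc1O | intermediate
3 | 2-[3-methoxy-4-(triisopropylsilyloxy)phenyl]-1,3-dithiane | COc1cc(C2SCCCS2)ccc1O[Si](C(C)C)(C(C)C)C(C)C | intermediate
4 | (S)-5-(hydroxymethyl)furan-2(5H)-one | O=C1C=C[C@@H](CO)O1 | starting material
5 | (S)-5-(DMTr-oxymethyl)furan-2(5H)-one | O=C1C=C[C@@H](COC(c2ccccc2)(c2ccc(OC)cc2)c2ccc(OC)cc2)O1 | intermediate
6 | syringaldehyde | COc1cc(C=O)cc(OC)c1O | starting material
7 | 4-(tert-butyldimethylsilyloxy)-3,5-dimethoxybenzaldehyde | COc1cc(C=O)cc(OC)c1O[Si](C)(C)C(C)(C)C | intermediate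
8 | 4-bromo-2,6-dimethoxyphenol | COc1cc(Br)cc(OC)c1O | starting material
9 | (S)-4-benzyl-3-(chloroacetyl)oxazolidin-2-one | O=C(CCl)N1C(=O)OC[C@@H]1Cc1ccccc1 | starting material
10 | (S)-4-benzyl-3-[(4-bromo-2,6-dimethoxyphenoxy)acetyl]oxazolidin-2-one | COc1cc(Br)cc(OC)c1OCC(=O)N1C(=O)OC[C@@H]1Cc1ccccc1 | intermediate
11 | (Z)-dibutylboron enolate of 10 | CCCCB(CCCC)O/C(N1C(=O)OC[C@@H]1Cc1ccccc1)=C\Oc1c(OC)cc(Br)cc1OC | intermediate
12 | (S)-4-benzyl-3-[(2S,3R)-2-(4-bromo-2,6-dimethoxyphenoxy)-3-hydroxy-3-(4-tert-butyldimethylsilyloxy-3,5-dimethoxyphenyl)propanoyl]oxazolidin-2-one | COc1cc(Br)cc(OC)c1O[C@H](C(=O)N1C(=O)OC[C@@H]1Cc1ccccc1)[C@H](O)c1cc(OC)c(O[Si](C)(C)C(C)(C)C)c(OC)c1 | intermediate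
13 | (1R,2R)-2-(4-bromo-2,6-dimethoxyphenoxy)-1-(4-tert-butyldimethylsilyloxy-3,5-dimethoxyphenyl)propane-1,3-diol | COc1cc(Br)cc(OC)c1O[C@H](CO)[C@H](O)c1cc(OC)c(O[Si](C)(C)C(C)(C)C)c(OC)c1 | intermediate
14 | ArS–Br, 5-bromo-2-{[(1R,2R)-1,3-bis(tert-butyldimethylsilyloxy)-1-(4-tert-butyldimethylsilyloxy-3,5-dimethoxyphenyl)propan-2-yl]oxy}-1,3-dimethoxybenzene | COc1cc(Br)cc(OC)c1O[C@H](CO[Si](C)(C)C(C)(C)C)[C@H](O[Si](C)(C)C(C)(C)C)c1cc(OC)c(O[Si](C)(C)C(C)(C)C)c(OC)c1 | intermediate
15 | ArS–Li, the aryllithium from 14 | COc1cc([Li])cc(OC)c1O[C@H](CO[Si](C)(C)C(C)(C)C)[C@H](O[Si](C)(C)C(C)(C)C)c1cc(OC)c(O[Si](C)(C)C(C)(C)C)c(OC)c1 | intermediate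
16 | ArS–CHO, 4-{[(1R,2R)-1,3-bis(tert-butyldimethylsilyloxy)-1-(4-tert-butyldimethylsilyloxy-3,5-dimethoxyphenyl)propan-2-yl]oxy}-3,5-dimethoxybenzaldehyde | COc1cc(C=O)cc(OC)c1O[C@H](CO[Si](C)(C)C(C)(C)C)[C@H](O[Si](C)(C)C(C)(C)C)c1cc(OC)c(O[Si](C)(C)C(C)(C)C)c(OC)c1 | intermediate
17 | 2-lithio-2-ArG-1,3-dithiane | [Li]C1(SCCCS1)c1ccc(O[Si](C(C)C)(C(C)C)C(C)C)c(OC)c1 | intermediate
18 | lithium enolate of (4S,5S)-4-(2-ArG-1,3-dithian-2-yl)-5-(DMTr-oxymethyl)dihydrofuran-2(3H)-one | COc1cc(C2(SCCCS2)[C@H]2C=C(O[Li])O[C@@H]2COC(c2ccccc2)(c2ccc(OC)cc2)c2ccc(OC)cc2)ccc1O[Si](C(C)C)(C(C)C)C(C)C | intermediate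
19 | (3R,4S,5S)-4-(2-ArG-1,3-dithian-2-yl)-5-(DMTr-oxymethyl)-3-[(S)-hydroxy(ArS)methyl]dihydrofuran-2(3H)-one | COc1cc(C2(SCCCS2)[C@@H]2[C@@H](COC(c3ccccc3)(c3ccc(OC)cc3)c3ccc(OC)cc3)OC(=O)[C@H]2[C@H](O)c2cc(OC)c(O[C@H](CO[Si](C)(C)C(C)(C)C)[C@H](O[Si](C)(C)C(C)(C)C)c3cc(OC)c(O[Si](C)(C)C(C)(C)C)c(OC)c3)c(OC)c2)ccc1O[Si](C(C)C)(C(C)C)C(C)C | intermediate
20 | (3R,4S,5S)-4-(2-ArG-1,3-dithian-2-yl)-5-(hydroxymethyl)-3-[(S)-hydroxy(ArS)methyl]dihydrofuran-2(3H)-one | COc1cc(C2(SCCCS2)[C@@H]2[C@@H](CO)OC(=O)[C@H]2[C@H](O)c2cc(OC)c(O[C@H](CO[Si](C)(C)C(C)(C)C)[C@H](O[Si](C)(C)C(C)(C)C)c3cc(OC)c(O[Si](C)(C)C(C)(C)C)c(OC)c3)c(OC)c2)ccc1O[Si](C(C)C)(C(C)C)C(C)C | intermediate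
21 | (3R,4S,5S)-4-[3-methoxy-4-(triisopropylsilyloxy)benzoyl]-5-(hydroxymethyl)-3-[(S)-hydroxy(ArS)methyl]dihydrofuran-2(3H)-one | COc1cc(C(=O)[C@@H]2[C@@H](CO)OC(=O)[C@H]2[C@H](O)c2cc(OC)c(O[C@H](CO[Si](C)(C)C(C)(C)C)[C@H](O[Si](C)(C)C(C)(C)C)c3cc(OC)c(O[Si](C)(C)C(C)(C)C)c(OC)c3)c(OC)c2)ccc1O[Si](C(C)C)(C(C)C)C(C)C | intermediate
22 | (3R,4R,5S)-4-[(R)-hydroxy(ArG)methyl]-5-(hydroxymethyl)-3-[(S)-hydroxy(ArS)methyl]dihydrofuran-2(3H)-one | COc1cc([C@H](O)[C@@H]2[C@@H](CO)OC(=O)[C@H]2[C@H](O)c2cc(OC)c(O[C@H](CO[Si](C)(C)C(C)(C)C)[C@H](O[Si](C)(C)C(C)(C)C)c3cc(OC)c(O[Si](C)(C)C(C)(C)C)c(OC)c3)c(OC)c2)ccc1O[Si](C(C)C)(C(C)C)C(C)C | intermediate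
23 | (1R,2R,3S,4S)-1-ArG-4-ArS-2-[(S)-1,2-dihydroxyethyl]-3-(hydroxymethyl)butane-1,4-diol | COc1cc([C@H](O)[C@H]([C@H](O)CO)[C@@H](CO)[C@H](O)c2cc(OC)c(O[C@H](CO[Si](C)(C)C(C)(C)C)[C@H](O[Si](C)(C)C(C)(C)C)c3cc(OC)c(O[Si](C)(C)C(C)(C)C)c(OC)c3)c(OC)c2)ccc1O[Si](C(C)C)(C(C)C)C(C)C | intermediate
24 | (2R,3S)-4-hydroxy-2-[(R)-hydroxy(ArG)methyl]-3-[(S)-hydroxy(ArS)methyl]butanal (open form of the lactol) | COc1cc([C@H](O)[C@H](C=O)[C@@H](CO)[C@H](O)c2cc(OC)c(O[C@H](CO[Si](C)(C)C(C)(C)C)[C@H](O[Si](C)(C)C(C)(C)C)c3cc(OC)c(O[Si](C)(C)C(C)(C)C)c(OC)c3)c(OC)c2)ccc1O[Si](C(C)C)(C(C)C)C(C)C | intermediate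
25 | (1R,2S,3S,4S)-1-ArG-4-ArS-2,3-bis(hydroxymethyl)butane-1,4-diol | COc1cc([C@H](O)[C@H](CO)[C@@H](CO)[C@H](O)c2cc(OC)c(O[C@H](CO[Si](C)(C)C(C)(C)C)[C@H](O[Si](C)(C)C(C)(C)C)c3cc(OC)c(O[Si](C)(C)C(C)(C)C)c(OC)c3)c(OC)c2)ccc1O[Si](C(C)C)(C(C)C)C(C)C | intermediate
26 | bis(methanesulfonate) of 25 at the two primary hydroxyls | COc1cc([C@H](O)[C@H](COS(C)(=O)=O)[C@@H](COS(C)(=O)=O)[C@H](O)c2cc(OC)c(O[C@H](CO[Si](C)(C)C(C)(C)C)[C@H](O[Si](C)(C)C(C)(C)C)c3cc(OC)c(O[Si](C)(C)C(C)(C)C)c(OC)c3)c(OC)c2)ccc1O[Si](C(C)C)(C(C)C)C(C)C | intermediate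
27 | tetrasilyl ether of 28, (7R,8S,7'S,8'S)-7-ArG-7'-ArS furofuran | COc1cc([C@@H]2OC[C@@H]3[C@H]2CO[C@@H]3c2cc(OC)c(O[C@H](CO[Si](C)(C)C(C)(C)C)[C@H](O[Si](C)(C)C(C)(C)C)c3cc(OC)c(O[Si](C)(C)C(C)(C)C)c(OC)c3)c(OC)c2)ccc1O[Si](C(C)C)(C(C)C)C(C)C | intermediate
28 | CNP0317965.1, (7R,8S,7'S,8'S,7''R,8''R) | COc1cc([C@@H]2OC[C@@H]3[C@H]2CO[C@@H]3c2cc(OC)c(O[C@H](CO)[C@H](O)c3cc(OC)c(O)c(OC)c3)c(OC)c2)ccc1O | target

## Step count and risks

Total: 17 steps. Longest linear sequence: 13 steps (steps 5–17 through the aldehyde arm).

**Step 10 (key step).** The most likely failure is poor simple diastereoselection in the aldol, through partial equilibration of the lithium aldolate or an open transition state, which would give the syn carbinol beside the anti one. A lesser risk is proton transfer from the butenolide to the dithianyl anion. The fallback separates the two events. It sets out from 3 and 5: lithiated 3 is added to 5 and the enolate is quenched with acetic acid to give the trans lactone F1. F1 is then enolised with LDA at −78 °C, transmetallated with ClTi(OiPr)3 and treated with 16. The tighter chair of the titanium enolate, whose E geometry is again fixed by the ring, should raise the anti selectivity. The sequence comes back to the route at 19.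

**Step 13.** The aryl ketone has an α-branched, ring-bound alkyl side, so the catalyst may not tell the two flanks apart well, and alkoxyboranes formed from the free hydroxyls may deliver hydride without the catalyst. The result would be poor facial selectivity at C7. The fallback lets the substrate decide, using the C9 carbinol before it is cut down. It sets out from 19, with the DMTr ether still in place. LiBH4 opens the lactone to the dithiane triol F2. MeI and CaCO3 in aqueous acetonitrile give the β-hydroxy ketone F3. A Narasaka–Prasad reduction (Et2BOMe, NaBH4, THF–MeOH, −78 °C) should then deliver hydride through the boron chelate, and the 7,9-syn diol is the (7R)-carbinol F4. Removal of the DMTr group with Cl2CHCO2H as in step 11 returns to the route at 23.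

**Step 16.** Sulfonylation may spill over onto a benzylic hydroxyl, which would then ionise and lose its configuration, or the closure of ring B with its endo aryl group may be slow enough for side reactions of the mesylate. The fallback separates activation from closure. It sets out from 25: 2,4,6-triisopropylbenzenesulfonyl chloride in pyridine at 0 °C, a reagent that is selective for primary hydroxyls, gives the bis-sulfonate F5. F5 is then closed with NaH in THF at 0 °C through the alkoxides, which comes back to the route at 27.

**Step 5.** Phenoxide or carbonate may attack the imide carbonyl (acyl transfer) in place of the CH2Cl carbon. The fallback builds the ether before the imide. It sets out from 8: alkylation with bromoacetic acid in aqueous NaOH gives the aryloxyacetic acid F6. F6 is activated as the mixed pivalic anhydride (pivaloyl chloride, Et3N) and coupled with (S)-4-benzyloxazolidin-2-one in the presence of LiCl, which comes back to the route at 10.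

## Further compounds

F1 | step 10 | (4S,5S)-4-(2-ArG-1,3-dithian-2-yl)-5-(DMTr-oxymethyl)dihydrofuran-2(3H)-one | COc1cc(C2(SCCCS2)[C@@H]2[C@@H](COC(c3ccccc3)(c3ccc(OC)cc3)c3ccc(OC)cc3)OC(=O)C2)ccc1O[Si](C(C)C)(C(C)C)C(C)C
F2 | step 13 | dithiane triol from reduction of the lactone of 19 (DMTr ether retained) | COc1cc(C2(SCCCS2)[C@H]([C@H](O)COC(c2ccccc2)(c2ccc(OC)cc2)c2ccc(OC)cc2)[C@@H](CO)[C@H](O)c2cc(OC)c(O[C@H](CO[Si](C)(C)C(C)(C)C)[C@H](O[Si](C)(C)C(C)(C)C)c3cc(OC)c(O[Si](C)(C)C(C)(C)C)c(OC)c3)c(OC)c2)ccc1O[Si](C(C)C)(C(C)C)C(C)C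
F3 | step 13 | β-hydroxy aryl ketone from hydrolysis of the dithiane of F2 | COc1cc(C(=O)[C@H]([C@H](O)COC(c2ccccc2)(c2ccc(OC)cc2)c2ccc(OC)cc2)[C@@H](CO)[C@H](O)c2cc(OC)c(O[C@H](CO[Si](C)(C)C(C)(C)C)[C@H](O[Si](C)(C)C(C)(C)C)c3cc(OC)c(O[Si](C)(C)C(C)(C)C)c(OC)c3)c(OC)c2)ccc1O[Si](C(C)C)(C(C)C)C(C)C
F4 | step 13 | (7R)-tetraol, the 10-O-DMTr ether of 23 | COc1cc([C@H](O)[C@H]([C@H](O)COC(c2ccccc2)(c2ccc(OC)cc2)c2ccc(OC)cc2)[C@@H](CO)[C@H](O)c2cc(OC)c(O[C@H](CO[Si](C)(C)C(C)(C)C)[C@H](O[Si](C)(C)C(C)(C)C)c3cc(OC)c(O[Si](C)(C)C(C)(C)C)c(OC)c3)c(OC)c2)ccc1O[Si](C(C)C)(C(C)C)C(C)C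
F5 | step 16 | bis(2,4,6-triisopropylbenzenesulfonate) of 25 at the two primary hydroxyls | COc1cc([C@H](O)[C@H](COS(=O)(=O)c2c(C(C)C)cc(C(C)C)cc2C(C)C)[C@@H](COS(=O)(=O)c2c(C(C)C)cc(C(C)C)cc2C(C)C)[C@H](O)c2cc(OC)c(O[C@H](CO[Si](C)(C)C(C)(C)C)[C@H](O[Si](C)(C)C(C)(C)C)c3cc(OC)c(O[Si](C)(C)C(C)(C)C)c(OC)c3)c(OC)c2)ccc1O[Si](C(C)C)(C(C)C)C(C)C
F6 | step 5 | (4-bromo-2,6-dimethoxyphenoxy)acetic acid | COc1cc(Br)cc(OC)c1OCC(=O)O
A1 | alternative 1 | dihydrofuran-fused lactone with the C7'=C8' enol ether | COc1cc([C@@H]2OC(=O)C3=C(c4cc(OC)c(O[C@H](CO[Si](C)(C)C(C)(C)C)[C@H](O[Si](C)(C)C(C)(C)C)c5cc(OC)c(O[Si](C)(C)C(C)(C)C)c(OC)c5)c(OC)c4)OC[C@@H]23)ccc1O[Si](C(C)C)(C(C)C)C(C)C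
A2 | alternative 1 | lactone-fused aroyl cyclopropane (4-ArG-1-aroyl-3-oxabicyclo[3.1.0]hexan-2-one) | COc1cc([C@@H]2OC(=O)[C@@]3(C(=O)c4cc(OC)c(O[C@H](CO[Si](C)(C)C(C)(C)C)[C@H](O[Si](C)(C)C(C)(C)C)c5cc(OC)c(O[Si](C)(C)C(C)(C)C)c(OC)c5)c(OC)c4)C[C@@H]23)ccc1O[Si](C(C)C)(C(C)C)C(C)C
A3 | alternative 2 | cis-fused lactone ester with endo syringyl group | O=C1OC[C@@H]2[C@@]1(C(=O)OC)CO[C@@H]2c1cc(OC)c(O[C@H](CO[Si](C)(C)C(C)(C)C)[C@H](O[Si](C)(C)C(C)(C)C)c2cc(OC)c(O[Si](C)(C)C(C)(C)C)c(OC)c2)c(OC)c1
A4 | alternative 2 | threo epoxy alcohol, ArS-substituted oxiranylmethanol | O[C@@H]([C@@H]1OC1)c1cc(OC)c(O[C@H](CO[Si](C)(C)C(C)(C)C)[C@H](O[Si](C)(C)C(C)(C)C)c2cc(OC)c(O[Si](C)(C)C(C)(C)C)c(OC)c2)c(OC)c1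
A5 | alternative 2 | dimethyl methylenemalonate | C=C(C(=O)OC)C(=O)OC
A6 | alternative 3 | endo-syringyl, exo-guaiacyl furofuranone | COc1cc([C@@H]2OC(=O)[C@@H]3[C@H]2CO[C@@H]3c2cc(OC)c(O[C@H](CO[Si](C)(C)C(C)(C)C)[C@H](O[Si](C)(C)C(C)(C)C)c3cc(OC)c(O[Si](C)(C)C(C)(C)C)c(OC)c3)c(OC)c2)ccc1O[Si](C(C)C)(C(C)C)C(C)C
A7 | alternative 3 | α-diazo-γ-butyrolactone with the tethered syringylmethyl ether | COc1cc([C@@H]2OC(=O)C(=[N+]=[N-])[C@H]2COCc2cc(OC)c(O[C@H](CO[Si](C)(C)C(C)(C)C)[C@H](O[Si](C)(C)C(C)(C)C)c3cc(OC)c(O[Si](C)(C)C(C)(C)C)c(OC)c3)c(OC)c2)ccc1O[Si](C(C)C)(C(C)C)C(C)C
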